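**Plan**
- Each furan carries its chain only at C2 and has C3, C4 and C5 unsubstituted. Retrosynthetically it is taken back to a 2‑methoxy‑2,5‑dihydrofuran and cut at C3=C4, which leaves two vinyl groups on an allylic O,O‑acetal in which O1–C2 and O1–C5 already exist.
- Further cuts: the two acetal C–O bonds (allylic alcohol plus methoxyallene), the alcohol‑side diyne sp–sp bond, the ester C–O bond, the acid‑side diyne sp–sp bond and the two carbinol–vinyl C–C bonds.
- Forward: two ω‑alkynyl allylic alcohols come from vinyl Grignard additions; the acid‑side diyne is coupled first, the ester is made with 5‑bromopent‑4‑yn‑1‑ol, and the second diyne is coupled onto that ester. No protecting group is used.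
- Both allylic hydroxyls are then turned into methoxy acetals, both rings close in one ruthenium‑catalysed operation, and mild acid expels methanol to give the two furans last.
- Stereochemistry: the target has no stereocentre; the carbinol and acetal centres are carried as mixtures and end as sp2 carbons of the furans.

Key step: step 12

Remark: because the target is achiral, all chiral intermediates are planned as racemates or diastereomer mixtures.

**Step 1**
Reactants: 1 12‑bromododecan‑1‑ol; 2 lithium acetylide–ethylenediamine complex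
Product: 3 tetradec‑13‑yn‑1‑ol
Conditions: LiC≡CH·H2NCH2CH2NH2 (3 equiv), DMSO, 0 °C → rt; aq. NH4Cl
Reagents that add atoms: lithium acetylide–ethylenediamine complex 2, [Li+].[C-]#C.NCCN
Why: Acetylide alkylation: the primary bromide undergoes SN2 displacement by lithium acetylide in DMSO, the free hydroxyl merely consuming one equivalent of reagent as its lithium alkoxide.

**Step 2**
Reactants: 3 tetradec‑13‑yn‑1‑ol
Product: 4 tetradec‑13‑ynal
Conditions: TEMPO (10 mol%), PhI(OAc)2 (1.1 equiv), CH2Cl2, rt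
Reagents that add atoms: none
Why: TEMPO/PhI(OAc)2 oxidation proceeds through the oxoammonium salt, stops at the aldehyde without over‑oxidation and does not touch the terminal alkyne.

**Step 3**
Reactants: 4 tetradec‑13‑ynal; 5 vinylmagnesium bromide
Product: 6 rac‑hexadec‑1‑en‑15‑yn‑3‑ol
Conditions: CH2=CHMgBr (1.2 equiv), THF, −78 °C → −20 °C; aq. NH4Cl
Reagents that add atoms: vinylmagnesium bromide 5, C=C[Mg]Br
Why: Grignard 1,2‑addition to the unhindered aldehyde at −78 °C is faster than deprotonation of the remote terminal alkyne, and the carbinol centre, formed without control as a racemate, later becomes the sp2 C2 of a furan.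

**Step 4**
Reactants: 7 hex‑5‑ynoic acid; 8 N‑bromosuccinimide
Product: 9 6‑bromohex‑5‑ynoic acid
Conditions: NBS (1.1 equiv), AgNO3 (10 mol%), acetone, rt, dark
Reagents that add atoms: N‑bromosuccinimide 8, O=C1CCC(=O)N1Br
Why: Silver‑catalysed electrophilic bromination of a terminal alkyne with N‑bromosuccinimide goes through the silver acetylide and tolerates the free carboxylic acid.

**Step 5**
Reactants: 6 rac‑hexadec‑1‑en‑15‑yn‑3‑ol; 9 6‑bromohex‑5‑ynoic acid
Product: 10 rac‑20‑hydroxydocos‑21‑ene‑5,7‑diynoic acid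
Conditions: CuCl (10 mol%), NH2OH·HCl (30 mol%), 30% aq. n‑BuNH2, THF, 0 °C → rt, slow addition of 9 (1.2 equiv); then 1 M HCl to pH 3
Reagents that add atoms: none
Why: Cadiot–Chodkiewicz coupling: the copper acetylide of 6 couples with bromoalkyne 9 to the unsymmetrical 1,3‑diyne while hydroxylamine keeps copper monovalent and so suppresses oxidative homocoupling, and the carboxylate and allylic alcohol are spectators in aqueous amine.

**Step 6**
Reactants: 11 pent‑4‑yn‑1‑ol; 8 N‑bromosuccinimide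
Product: 12 5‑bromopent‑4‑yn‑1‑ol
Conditions: NBS (1.1 equiv), AgNO3 (10 mol%), acetone, rt, dark
Reagents that add atoms: N‑bromosuccinimide 8, O=C1CCC(=O)N1Br
Why: The same silver‑catalysed alkyne bromination as in step 4, to which the primary hydroxyl is inert.

**Step 7**
Reactants: 10 rac‑20‑hydroxydocos‑21‑ene‑5,7‑diynoic acid; 12 5‑bromopent‑4‑yn‑1‑ol
Product: 13 rac‑5‑bromopent‑4‑yn‑1‑yl 20‑hydroxydocos‑21‑ene‑5,7‑diynoate
Conditions: 12 (3 equiv), N,N'‑dicyclohexylcarbodiimide (1.1 equiv), 4‑(dimethylamino)pyridine (10 mol%), CH2Cl2, 0 °C → rt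
Reagents that add atoms: none
Why: Steglich esterification: the unhindered primary alcohol 12, used in excess, intercepts the acylpyridinium intermediate far faster than the hindered secondary allylic hydroxyl of 10, and the bromoalkyne and diyne are inert to carbodiimide and DMAP.

**Step 8**
Reactants: 14 hept‑6‑yn‑1‑ol
Product: 15 hept‑6‑ynal
Conditions: TEMPO (10 mol%), PhI(OAc)2 (1.1 equiv), CH2Cl2, rt
Reagents that add atoms: none
Why: The oxoammonium oxidation of step 2 applied to a shorter alkynol, the volatile aldehyde being carried on without prolonged evaporation.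

**Step 9**
Reactants: 15 hept‑6‑ynal; 5 vinylmagnesium bromide
Product: 16 rac‑non‑1‑en‑8‑yn‑3‑ol
Conditions: CH2=CHMgBr (1.2 equiv), THF, −78 °C → −20 °C; aq. NH4Cl
Reagents that add atoms: vinylmagnesium bromide 5, C=C[Mg]Br
Why: Grignard 1,2‑addition as in step 3, again giving a racemic allylic alcohol whose stereocentre is later destroyed.

**Step 10**
Reactants: 13 rac‑5‑bromopent‑4‑yn‑1‑yl 20‑hydroxydocos‑21‑ene‑5,7‑diynoate; 16 rac‑non‑1‑en‑8‑yn‑3‑ol
Product: 17 12‑hydroxytetradec‑13‑ene‑4,6‑diyn‑1‑yl 20‑hydroxydocos‑21‑ene‑5,7‑diynoate (mixture of diastereomers)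
Conditions: 16 (2 equiv), CuCl (10 mol%), NH2OH·HCl (30 mol%), 30% aq. n‑BuNH2, THF, 0 °C, slow addition of 13
Reagents that add atoms: none
Why: Cadiot–Chodkiewicz coupling of bromoalkyne 13 with an excess of the cheap alkyne 16 under slow addition, which limits homocoupling of 13, while the unactivated ester withstands brief exposure to dilute butylamine at 0 °C.

**Step 11**
Reactants: 17 12‑hydroxytetradec‑13‑ene‑4,6‑diyn‑1‑yl 20‑hydroxydocos‑21‑ene‑5,7‑diynoate; 18 methoxyallene
Product: 19 12‑[(1‑methoxyprop‑2‑en‑1‑yl)oxy]tetradec‑13‑ene‑4,6‑diyn‑1‑yl 20‑[(1‑methoxyprop‑2‑en‑1‑yl)oxy]docos‑21‑ene‑5,7‑diynoate (mixture of diastereomers)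
Conditions: methoxyallene (6 equiv), Pd(OAc)2 (10 mol%), 1,3‑bis(diphenylphosphino)propane (12 mol%), Et3N (3 equiv), MeCN–THF, rt; chromatography on Et3N‑treated silica
Reagents that add atoms: methoxyallene 18, COC=C=C
Why: Palladium‑catalysed hydroalkoxylation of an alkoxyallene: a palladium hydride generated from zerovalent palladium adds to methoxyallene to give a methoxy‑substituted π‑allyl complex that each allylic alkoxide attacks at the oxygen‑bearing terminus, giving the O,O‑acetals under basic conditions as an uncontrolled and inconsequential mixture at the two new acetal centres.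

**Step 12**
Reactants: 19 12‑[(1‑methoxyprop‑2‑en‑1‑yl)oxy]tetradec‑13‑ene‑4,6‑diyn‑1‑yl 20‑[(1‑methoxyprop‑2‑en‑1‑yl)oxy]docos‑21‑ene‑5,7‑diynoate
Product: 20 11‑(5‑methoxy‑2,5‑dihydrofuran‑2‑yl)undeca‑4,6‑diyn‑1‑yl 19‑(5‑methoxy‑2,5‑dihydrofuran‑2‑yl)nonadeca‑5,7‑diynoate (mixture of diastereomers)
Conditions: second‑generation Grubbs catalyst (H2IMes)(PCy3)Cl2Ru=CHPh (2 × 5 mol%), CH2Cl2 (0.005 M), 40 °C, argon sparge
Reagents that add atoms: none
Why: The ruthenium benzylidene exchanges onto a terminal vinyl group of each acetal, and [2+2] cycloaddition with the neighbouring vinyl group followed by cycloreversion of the ruthenacyclobutane forms the ring C3=C4 bond and expels ethylene (olefin metathesis by the Chauvin mechanism). The closest known reaction type is ring‑closing metathesis of allylic mixed acetals derived from alkoxyallenes to 2‑alkoxy‑2,5‑dihydrofurans. Each of the two rings closes as a five‑membered ring from a 4‑oxa‑1,6‑diene by carbon–carbon double‑bond formation between the two olefin termini, both ring C–O bonds being already in place. No stereocentre is created; the carbinol and acetal centres pass through as a diastereomer mixture and vanish in step 13. The step needs diene closure to outrun enyne metathesis at the 1,3‑diynes and intermolecular cross‑metathesis. This is secured by the 1,6‑relationship of two unhindered monosubstituted olefins, by the internal, conjugated alkynes lying at least four methylene groups from any carbinol carbon, by high dilution and by sweeping out ethylene.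

**Step 13**
Reactants: 20 11‑(5‑methoxy‑2,5‑dihydrofuran‑2‑yl)undeca‑4,6‑diyn‑1‑yl 19‑(5‑methoxy‑2,5‑dihydrofuran‑2‑yl)nonadeca‑5,7‑diynoate
Product: 21 11‑(furan‑2‑yl)undeca‑4,6‑diyn‑1‑yl 19‑(furan‑2‑yl)nonadeca‑5,7‑diynoate
Conditions: pyridinium p‑toluenesulfonate (10 mol%), CH2Cl2, rt
Reagents that add atoms: none
Why: Acid‑catalysed 1,4‑elimination of methanol: ionisation of each acetal gives a cyclic oxocarbenium ion that loses the proton at the chain‑bearing ring carbon, and the gain in furan aromaticity drives both eliminations under acid mild enough for the ester and diynes.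

**Compound list**
1 | 12‑bromododecan‑1‑ol | OCCCCCCCCCCCCBr | starting material
2 | lithium acetylide–ethylenediamine complex, LiC≡CH·H2NCH2CH2NH2 | [Li+].[C-]#C.NCCN | starting material
3 | tetradec‑13‑yn‑1‑ol | OCCCCCCCCCCCCC#C | intermediate
4 | tetradec‑13‑ynal | O=CCCCCCCCCCCCC#C | intermediate
5 | vinylmagnesium bromide | C=C[Mg]Br | starting material
6 | rac‑hexadec‑1‑en‑15‑yn‑3‑ol | C=CC(O)CCCCCCCCCCCC#C | intermediate
7 | hex‑5‑ynoic acid | OC(=O)CCCC#C | starting material
8 | N‑bromosuccinimide | O=C1CCC(=O)N1Br | starting material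
9 | 6‑bromohex‑5‑ynoic acid | OC(=O)CCCC#CBr | intermediate
10 | rac‑20‑hydroxydocos‑21‑ene‑5,7‑diynoic acid | OC(=O)CCCC#CC#CCCCCCCCCCCCC(O)C=C | intermediate
11 | pent‑4‑yn‑1‑ol | OCCCC#C | starting material
12 | 5‑bromopent‑4‑yn‑1‑ol | OCCCC#CBr | intermediate
13 | rac‑5‑bromopent‑4‑yn‑1‑yl 20‑hydroxydocos‑21‑ene‑5,7‑diynoate | BrC#CCCCOC(=O)CCCC#CC#CCCCCCCCCCCCC(O)C=C | intermediate
14 | hept‑6‑yn‑1‑ol | OCCCCCC#C | starting material
15 | hept‑6‑ynal | O=CCCCCC#C | intermediate
16 | rac‑non‑1‑en‑8‑yn‑3‑ol | C=CC(O)CCCCC#C | intermediate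
17 | 12‑hydroxytetradec‑13‑ene‑4,6‑diyn‑1‑yl 20‑hydroxydocos‑21‑ene‑5,7‑diynoate, mixture of diastereomers | O=C(CCCC#CC#CCCCCCCCCCCCC(O)C=C)OCCCC#CC#CCCCCC(O)C=C | intermediate
18 | methoxyallene (1‑methoxypropa‑1,2‑diene) | COC=C=C | starting material
19 | 12‑[(1‑methoxyprop‑2‑en‑1‑yl)oxy]tetradec‑13‑ene‑4,6‑diyn‑1‑yl 20‑[(1‑methoxyprop‑2‑en‑1‑yl)oxy]docos‑21‑ene‑5,7‑diynoate, mixture of diastereomers | O=C(CCCC#CC#CCCCCCCCCCCCC(C=C)OC(OC)C=C)OCCCC#CC#CCCCCC(C=C)OC(OC)C=C | intermediate
20 | 11‑(5‑methoxy‑2,5‑dihydrofuran‑2‑yl)undeca‑4,6‑diyn‑1‑yl 19‑(5‑methoxy‑2,5‑dihydrofuran‑2‑yl)nonadeca‑5,7‑diynoate, mixture of diastereomers | O=C(CCCC#CC#CCCCCCCCCCCCC1C=CC(OC)O1)OCCCC#CC#CCCCCC1C=CC(OC)O1 | intermediate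
21 | 11‑(furan‑2‑yl)undeca‑4,6‑diyn‑1‑yl 19‑(furan‑2‑yl)nonadeca‑5,7‑diynoate | O=C(CCCC#CC#CCCCCCCCCCCCc1ccco1)OCCCC#CC#CCCCCc1ccco1 | target

**Count**
Total steps: 13. Longest linear sequence: 9 steps (steps 1, 2, 3, 5, 7, 10, 11, 12, 13).

**Steps most likely to fail**

Step 12. The ruthenium carbene may be diverted into enyne metathesis at a conjugated diyne and held there as a vinylcarbene, or may cross‑couple vinyl groups of different molecules, so that the twofold closure stalls and oligomers form. The fallback makes each furan before any diyne exists and without metathesis; it sets out from aldehydes 4 and 15.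
- Addition of the Grignard reagent BrMgCH2CH2CH(OCH2CH2O), prepared from 2‑(2‑bromoethyl)‑1,3‑dioxolane and magnesium, to 4 would give 1‑(1,3‑dioxolan‑2‑yl)hexadec‑15‑yn‑3‑ol F1.
- Dess–Martin oxidation would give 1‑(1,3‑dioxolan‑2‑yl)hexadec‑15‑yn‑3‑one F2.
- Aqueous HCl in THF would unmask the 4‑oxoaldehyde, which closes by Paal–Knorr cyclodehydration to 2‑(tridec‑12‑yn‑1‑yl)furan F3.
- Cadiot–Chodkiewicz coupling of this alkyne with 9 would give 19‑(furan‑2‑yl)nonadeca‑5,7‑diynoic acid F4.
- The same three operations on 15 would give 1‑(1,3‑dioxolan‑2‑yl)non‑8‑yn‑3‑ol F5, 1‑(1,3‑dioxolan‑2‑yl)non‑8‑yn‑3‑one F6 and 2‑(hex‑5‑yn‑1‑yl)furan F7.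
- Coupling of that alkyne with 12 would give 11‑(furan‑2‑yl)undeca‑4,6‑diyn‑1‑ol F8.
- Carbodiimide esterification of the furyl acid with the furyl alcohol comes back to the route at 21.

Step 11. The twofold addition may stop at a mono‑acetal, the palladium hydride may add across a diyne, or the acid‑labile acetals may hydrolyse during isolation. The fallback delivers the acetal carbons by acid‑catalysed acetal exchange and sets out from 17.
- 3,3‑Diethoxyprop‑1‑ene (acrolein diethyl acetal, excess) and catalytic pyridinium p‑toluenesulfonate in toluene, with ethanol removed under reduced pressure, would give 12‑[(1‑ethoxyprop‑2‑en‑1‑yl)oxy]tetradec‑13‑ene‑4,6‑diyn‑1‑yl 20‑[(1‑ethoxyprop‑2‑en‑1‑yl)oxy]docos‑21‑ene‑5,7‑diynoate F9 as a diastereomer mixture.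
- Ring‑closing metathesis under the conditions of step 12 would give 11‑(5‑ethoxy‑2,5‑dihydrofuran‑2‑yl)undeca‑4,6‑diyn‑1‑yl 19‑(5‑ethoxy‑2,5‑dihydrofuran‑2‑yl)nonadeca‑5,7‑diynoate F10.
- Loss of ethanol under the acid of step 13 comes back to the route at 21.

Step 10. Reductive homocoupling of the advanced bromoalkyne 13 and slow aminolysis of its ester by butylamine may erode the coupling. The fallback forms the second diyne before the ester and sets out from 16 and 12.
- Cadiot–Chodkiewicz coupling of 16 with 12 would give tetradec‑13‑ene‑4,6‑diyne‑1,12‑diol F11.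
- Carbodiimide esterification of acid 10 with an excess of this diol, whose primary hydroxyl reacts ahead of the secondary allylic ones, comes back to the route at 17.

**Further compounds**
F1 | step 12 | 1‑(1,3‑dioxolan‑2‑yl)hexadec‑15‑yn‑3‑ol | C#CCCCCCCCCCCCC(O)CCC1OCCO1
F2 | step 12 | 1‑(1,3‑dioxolan‑2‑yl)hexadec‑15‑yn‑3‑one | C#CCCCCCCCCCCCC(=O)CCC1OCCO1
F3 | step 12 | 2‑(tridec‑12‑yn‑1‑yl)furan | C#CCCCCCCCCCCCc1ccco1
F4 | step 12 | 19‑(furan‑2‑yl)nonadeca‑5,7‑diynoic acid | OC(=O)CCCC#CC#CCCCCCCCCCCCc1ccco1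
F5 | step 12 | 1‑(1,3‑dioxolan‑2‑yl)non‑8‑yn‑3‑ol | C#CCCCCC(O)CCC1OCCO1
F6 | step 12 | 1‑(1,3‑dioxolan‑2‑yl)non‑8‑yn‑3‑one | C#CCCCCC(=O)CCC1OCCO1
F7 | step 12 | 2‑(hex‑5‑yn‑1‑yl)furan | C#CCCCCc1ccco1
F8 | step 12 | 11‑(furan‑2‑yl)undeca‑4,6‑diyn‑1‑ol | OCCCC#CC#CCCCCc1ccco1
F9 | step 11 | 12‑[(1‑ethoxyprop‑2‑en‑1‑yl)oxy]tetradec‑13‑ene‑4,6‑diyn‑1‑yl 20‑[(1‑ethoxyprop‑2‑en‑1‑yl)oxy]docos‑21‑ene‑5,7‑diynoate, mixture of diastereomers | O=C(CCCC#CC#CCCCCCCCCCCCC(C=C)OC(OCC)C=C)OCCCC#CC#CCCCCC(C=C)OC(OCC)C=C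
F10 | step 11 | 11‑(5‑ethoxy‑2,5‑dihydrofuran‑2‑yl)undeca‑4,6‑diyn‑1‑yl 19‑(5‑ethoxy‑2,5‑dihydrofuran‑2‑yl)nonadeca‑5,7‑diynoate, mixture of diastereomers | O=C(CCCC#CC#CCCCCCCCCCCCC1C=CC(OCC)O1)OCCCC#CC#CCCCCC1C=CC(OCC)O1
F11 | step 10 | tetradec‑13‑ene‑4,6‑diyne‑1,12‑diol | OCCCC#CC#CCCCCC(O)C=C
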